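The disconnection on which everything rests is the C6–C7 bond of the seven-membered ring B. The oxygens on C6 and C8 are 1,3-related across C7, which makes this an aldol bond, and the cis C9=C10 alkene of ring B holds the two reacting carbons close. A samarium diiodide Reformatsky cyclisation turns a bromomethyl ketone into the C7 enolate without base, closes ring B onto the C6 aldehyde and sets the C6 carbinol in one operation. Its precursor is a cyclopentane (ring A) bearing the quaternary C1 with a (Z)-4-bromo-3-oxobut-1-enyl arm, a trans C5 formyl group and the silylated C4 isopropyl carbinol.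

Key step: step 10

Remark: atoms are numbered C1–C10 as in the daucane skeleton (C1 methyl-bearing ring-fusion carbon, C4 isopropyl carbinol, C5 ring-fusion CH, C6 acyloxy carbon, C8 methyl carbinol), β means the face of the C1 methyl, and the ligand enantiomer in step 1 is assumed to be the one that gives the (S)-configured quaternary carbon of 5.

Step 1
Reactants: 1 3-methylcyclopent-2-en-1-one; 2 trimethylsilylacetylene
Product: 5 triethyl({(3S)-3-methyl-3-[1-(trimethylsilyl)ethenyl]cyclopent-1-en-1-yl}oxy)silane, via alkenylalane 3 (not isolated), via aluminium enolate 4 (not isolated)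
Conditions: 2, (iBu)2AlH, hexane/THF, 55 °C; then 1, Cu(OTf)2 (5 mol %), chiral sulfonate-bearing imidazolinium salt (NHC precursor, 5 mol %), THF, −78 → −15 °C; then Et3SiOTf, −78 → 0 °C
Reagents that add atoms: triethylsilyl trifluoromethanesulfonate, CC[Si](CC)(CC)OS(=O)(=O)C(F)(F)F
Why: Copper–NHC-catalysed asymmetric conjugate addition of the alkenylalane formed by hydroalumination of 2 builds the quaternary C1 with the catalyst choosing the enone face, and silyl triflate capture of the regiodefined aluminium enolate gives the C4=C5 enol silyl ether, the 1-silylvinyl group being used because it is far bulkier than the C1 methyl.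

Step 2
Reactants: 5
Product: 6 (2S,3S)-2-(dimethoxymethyl)-3-methyl-3-[1-(trimethylsilyl)ethenyl]cyclopentan-1-one
Conditions: HC(OMe)3, Me3SiOTf (10 mol %), CH2Cl2, −78 → −40 °C
Reagents that add atoms: trimethyl orthoformate, COC(OC)OC
Why: Mukaiyama-type addition of the enol silyl ether to the dimethoxycarbenium ion (Noyori conditions) puts the masked C6 aldehyde on C5 anti to the bulky 1-silylvinyl group of the adjacent quaternary C1, hence cis to the C1 methyl, which is also the more stable arrangement at the epimerisable C5.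

Step 3
Reactants: 6; 7 isopropylmagnesium chloride
Product: 8 (1R,2R,3S)-2-(dimethoxymethyl)-3-methyl-1-(propan-2-yl)-3-[1-(trimethylsilyl)ethenyl]cyclopentan-1-ol
Conditions: LaCl3·2LiCl (1 equiv), THF, rt; then iPrMgCl, 0 °C; aq. NH4Cl
Reagents that add atoms: none
Why: Lanthanum-assisted Grignard 1,2-addition suppresses enolisation and β-hydride reduction, and isopropyl enters the cyclopentanone anti to the adjacent C5 dimethoxymethyl group and the pseudo-axial C1 methyl, so that the C4 oxygen ends cis to C6 and isopropyl trans.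

Step 4
Reactants: 8
Product: 9 triethyl({(1R,2R,3S)-2-(dimethoxymethyl)-3-methyl-1-(propan-2-yl)-3-[1-(trimethylsilyl)ethenyl]cyclopentyl}oxy)silane
Conditions: KN(SiMe3)2, THF, −78 °C; then Et3SiCl, −78 → 0 °C
Reagents that add atoms: chlorotriethylsilane, CC[Si](CC)(CC)Cl
Why: O-Silylation of the potassium alkoxide caps the hindered tertiary C4 hydroxyl under basic conditions that leave the dimethyl acetal alone, and the ether later prevents retro-aldol cleavage of the C6 aldehyde.

Step 5
Reactants: 9
Product: 10 triethyl({(1R,2R,3S)-2-(dimethoxymethyl)-3-(1-iodoethenyl)-3-methyl-1-(propan-2-yl)cyclopentyl}oxy)silane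
Conditions: N-iodosuccinimide, MeCN/ClCH2CN (4:1), 0 °C → rt, dark
Reagents that add atoms: N-iodosuccinimide, O=C1CCC(=O)N1I
Why: Electrophilic iododesilylation (ipso substitution of the vinylsilane) exchanges silicon for iodine at C10, and neither the acetal nor the silyl ether can intercept the iodonium ion because both sit trans to the alkenyl arm.

Step 6
Reactants: 10
Product: 12 3-[(1S,2R,3R)-2-(dimethoxymethyl)-1-methyl-3-(propan-2-yl)-3-[(triethylsilyl)oxy]cyclopentyl]-N-methoxy-N-methylprop-2-ynamide, via lithium acetylide 11 (not isolated)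
Conditions: LiN(iPr)2 (2.5 equiv), THF, −78 → 0 °C; then ClC(O)N(OMe)Me, −78 °C → rt
Reagents that add atoms: N-methoxy-N-methylcarbamoyl chloride, CON(C)C(Cl)=O
Why: Base-induced dehydroiodination of the 2-iodoalkene (as with enol triflates of methyl ketones) and deprotonation give lithium acetylide 11, whose C-acylation by the carbamoyl chloride attaches C8 as a Weinreb ynamide.

Step 7
Reactants: 12
Product: 13 (2Z)-3-[(1R,2R,3R)-2-(dimethoxymethyl)-1-methyl-3-(propan-2-yl)-3-[(triethylsilyl)oxy]cyclopentyl]-N-methoxy-N-methylprop-2-enamide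
Conditions: H2 (1 atm), Pd/CaCO3 poisoned with Pb(OAc)2, quinoline, EtOAc, rt
Reagents that add atoms: none
Why: Lindlar semihydrogenation adds both hydrogens to the same side of the ynamide and stops at the alkene, which fixes the (Z)-geometry of C9=C10 needed for ring B.

Step 8
Reactants: 13
Product: 15 (3Z)-1-bromo-4-[(1R,2R,3R)-2-(dimethoxymethyl)-1-methyl-3-(propan-2-yl)-3-[(triethylsilyl)oxy]cyclopentyl]but-3-en-2-one, via tetrahedral adduct 14 (not isolated)
Conditions: CH2Br2, MeLi·LiBr (slow addition), THF, −78 °C; then AcOH, −78 °C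
Reagents that add atoms: dibromomethane, BrCBr
Why: Bromomethyllithium formed by bromine–lithium exchange adds once to the Weinreb amide (carbenoid homologation), the chelated adduct 14 holds until the acidic quench, and the quench also protonates the liberated amine so that it cannot add to or isomerise the (Z)-enone.

Step 9
Reactants: 15
Product: 16 (1R,2R,5R)-2-[(1Z)-4-bromo-3-oxobut-1-en-1-yl]-2-methyl-5-(propan-2-yl)-5-[(triethylsilyl)oxy]cyclopentane-1-carbaldehyde
Conditions: pyridinium p-toluenesulfonate, acetone/H2O, 40 °C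
Reagents that add atoms: water, O
Why: Mild acid-catalysed acetal hydrolysis frees the C6 aldehyde without cleaving the hindered tertiary silyl ether or isomerising the (Z)-enone, and C5 keeps its configuration because the formyl group already lies trans to both the isopropyl group and the C1 arm, the thermodynamically preferred arrangement.

Step 10
Reactants: 16
Product: 18 (3R,3aS,4S,8aR)-4-hydroxy-8a-methyl-3-(propan-2-yl)-3-[(triethylsilyl)oxy]-2,3,3a,4,5,8a-hexahydroazulen-6(1H)-one, via samarium enolate 17 (not isolated)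
Conditions: SmI2 (2.5 equiv), THF, −78 °C, slow addition of 16 (high dilution); aq. NH4Cl
Reagents that add atoms: none
Why: Two single-electron transfers from divalent samarium cleave the C7–Br bond and give the trivalent samarium enolate 17 under neutral conditions, so the C5 stereocentre next to the aldehyde is not epimerised and neither the enone nor the aldehyde is reduced at −78 °C. The enolate carbon C7 then adds to the C6 aldehyde in an intramolecular samarium Reformatsky aldol addition, the closest precedent being samarium diiodide closures of seven- to nine-membered rings from α-bromo ketones tethered to aldehydes. Ring B closes in a 7-(enolendo)-exo-trig mode, helped by the cis C9=C10 alkene and the trans disposition of the two arms on ring A, which bring C7 within bonding distance of C6. The new C6 stereocentre is controlled by the C5 centre and by the samarium chelate between the enolate and aldehyde oxygens: in the chair-like transition state the C6–O bond sits pseudo-equatorial, away from the pseudo-axial C1 methyl, which should give the 6α-hydroxyl with H6 anti to H5. The step needs chemoselective reduction of the carbon–bromine bond and ring closure faster than enolate protonation, which the fast reduction of α-bromo ketones, high dilution and the absence of proton sources should secure.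

Step 11
Reactants: 18
Product: 19 (3R,3aS,4S,6S,8aR)-6,8a-dimethyl-3-(propan-2-yl)-3-[(triethylsilyl)oxy]-1,2,3,3a,4,5,6,8a-octahydroazulene-4,6-diol
Conditions: MeLi, CeCl3 (3 equiv each), THF, −78 °C; aq. NH4Cl
Reagents that add atoms: methyllithium, [Li]C
Why: The weakly basic organocerium reagent adds 1,2 to the enone without retro-aldol cleavage or dehydration, and methyl is expected to enter C8 from the α face (equatorial attack, anti to the pseudo-axial C1 methyl), which gives the 8β-hydroxy-8α-methyl carbinol.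

Step 12
Reactants: 20 vanillic acid
Product: 22 4-[(tert-butyldimethylsilyl)oxy]-3-methoxybenzoic acid, via silyl ester 21 (not isolated)
Conditions: tBuMe2SiCl (2.2 equiv), imidazole, DMF, rt; then AcOH/THF/H2O, rt
Reagents that add atoms: tert-butyldimethylsilyl chloride, CC(C)(C)[Si](C)(C)Cl
Why: Bis-silylation followed by selective hydrolysis of the labile silyl ester leaves the acid free and the phenol masked as its aryl silyl ether (standard phenol protection).

Step 13
Reactants: 19; 22
Product: 24 (3R,3aS,4S,6S,8aR)-6-hydroxy-6,8a-dimethyl-3-(propan-2-yl)-3-[(triethylsilyl)oxy]-1,2,3,3a,4,5,6,8a-octahydroazulen-4-yl 4-[(tert-butyldimethylsilyl)oxy]-3-methoxybenzoate, via mixed anhydride 23 (not isolated)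
Conditions: 22, 2,4,6-trichlorobenzoyl chloride, Et3N, THF, rt; then 19, DMAP, toluene, rt → 40 °C
Reagents that add atoms: none
Why: Yamaguchi esterification through mixed anhydride 23 acylates only the secondary C6 hydroxyl, the tertiary allylic C8 hydroxyl and the silylated C4 oxygen being unreactive, and no stereocentre is touched.

Step 14
Reactants: 24
Product: 25 (3R,3aS,4S,6S,8aR)-3,6-dihydroxy-6,8a-dimethyl-3-(propan-2-yl)-1,2,3,3a,4,5,6,8a-octahydroazulen-4-yl 4-hydroxy-3-methoxybenzoate
Conditions: Bu4NF, AcOH, THF, 0 °C → rt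
Reagents that add atoms: none
Why: Fluoride-induced desilylation removes the aryl and the tertiary alkyl silyl ethers under buffered, non-acidic conditions that spare the benzoate and the acid-sensitive tertiary allylic alcohol.

Compound list
1 | 3-methylcyclopent-2-en-1-one | CC1=CC(=O)CC1 | starting material
2 | trimethylsilylacetylene | C#C[Si](C)(C)C | starting material
3 | diisobutyl[1-(trimethylsilyl)ethenyl]alumane | C=C([Si](C)(C)C)[Al](CC(C)C)CC(C)C | intermediate
4 | diisobutylaluminium (3S)-3-methyl-3-[1-(trimethylsilyl)ethenyl]cyclopent-1-en-1-olate | C1=C(O[Al](CC(C)C)CC(C)C)CC[C@]1(C)C(=C)[Si](C)(C)C | intermediate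
5 | triethyl({(3S)-3-methyl-3-[1-(trimethylsilyl)ethenyl]cyclopent-1-en-1-yl}oxy)silane | C1=C(O[Si](CC)(CC)CC)CC[C@]1(C)C(=C)[Si](C)(C)C | intermediate
6 | (2S,3S)-2-(dimethoxymethyl)-3-methyl-3-[1-(trimethylsilyl)ethenyl]cyclopentan-1-one (acetal cis to methyl) | COC(OC)[C@H]1C(=O)CC[C@]1(C)C(=C)[Si](C)(C)C | intermediate
7 | isopropylmagnesium chloride | CC(C)[Mg]Cl | starting material
8 | (1R,2R,3S)-2-(dimethoxymethyl)-3-methyl-1-(propan-2-yl)-3-[1-(trimethylsilyl)ethenyl]cyclopentan-1-ol | COC(OC)[C@H]1[C@](O)(C(C)C)CC[C@]1(C)C(=C)[Si](C)(C)C | intermediate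
9 | triethyl({(1R,2R,3S)-2-(dimethoxymethyl)-3-methyl-1-(propan-2-yl)-3-[1-(trimethylsilyl)ethenyl]cyclopentyl}oxy)silane | COC(OC)[C@H]1[C@](O[Si](CC)(CC)CC)(C(C)C)CC[C@]1(C)C(=C)[Si](C)(C)C | intermediate
10 | triethyl({(1R,2R,3S)-2-(dimethoxymethyl)-3-(1-iodoethenyl)-3-methyl-1-(propan-2-yl)cyclopentyl}oxy)silane | COC(OC)[C@H]1[C@](O[Si](CC)(CC)CC)(C(C)C)CC[C@]1(C)C(I)=C | intermediate
11 | lithium acetylide of the C1 ethynyl cyclopentane (C9 lithiated) | COC(OC)[C@H]1[C@](O[Si](CC)(CC)CC)(C(C)C)CC[C@]1(C)C#C[Li] | intermediate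
12 | 3-[(1S,2R,3R)-2-(dimethoxymethyl)-1-methyl-3-(propan-2-yl)-3-[(triethylsilyl)oxy]cyclopentyl]-N-methoxy-N-methylprop-2-ynamide | COC(OC)[C@H]1[C@](O[Si](CC)(CC)CC)(C(C)C)CC[C@]1(C)C#CC(=O)N(C)OC | intermediate
13 | (2Z)-3-[(1R,2R,3R)-2-(dimethoxymethyl)-1-methyl-3-(propan-2-yl)-3-[(triethylsilyl)oxy]cyclopentyl]-N-methoxy-N-methylprop-2-enamide | COC(OC)[C@H]1[C@](O[Si](CC)(CC)CC)(C(C)C)CC[C@]1(C)/C=C\C(=O)N(C)OC | intermediate
14 | lithium alkoxide adduct of bromomethyllithium to Weinreb amide 13 | COC(OC)[C@H]1[C@](O[Si](CC)(CC)CC)(C(C)C)CC[C@]1(C)/C=C\C(O[Li])(CBr)N(C)OC | intermediate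
15 | (3Z)-1-bromo-4-[(1R,2R,3R)-2-(dimethoxymethyl)-1-methyl-3-(propan-2-yl)-3-[(triethylsilyl)oxy]cyclopentyl]but-3-en-2-one | COC(OC)[C@H]1[C@](O[Si](CC)(CC)CC)(C(C)C)CC[C@]1(C)/C=C\C(=O)CBr | intermediate
16 | (1R,2R,5R)-2-[(1Z)-4-bromo-3-oxobut-1-en-1-yl]-2-methyl-5-(propan-2-yl)-5-[(triethylsilyl)oxy]cyclopentane-1-carbaldehyde | O=C[C@H]1[C@](O[Si](CC)(CC)CC)(C(C)C)CC[C@]1(C)/C=C\C(=O)CBr | intermediate
17 | diiodosamarium C7 enolate of 16 | O=C[C@H]1[C@](O[Si](CC)(CC)CC)(C(C)C)CC[C@]1(C)/C=C\C(=C)O[Sm](I)I | intermediate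
18 | (3R,3aS,4S,8aR)-4-hydroxy-8a-methyl-3-(propan-2-yl)-3-[(triethylsilyl)oxy]-2,3,3a,4,5,8a-hexahydroazulen-6(1H)-one (6α-hydroxy, trans-fused) | O[C@H]1CC(=O)C=C[C@@]2(C)CC[C@@](O[Si](CC)(CC)CC)(C(C)C)[C@H]12 | intermediate
19 | (3R,3aS,4S,6S,8aR)-6,8a-dimethyl-3-(propan-2-yl)-3-[(triethylsilyl)oxy]-1,2,3,3a,4,5,6,8a-octahydroazulene-4,6-diol | O[C@H]1C[C@](C)(O)C=C[C@@]2(C)CC[C@@](O[Si](CC)(CC)CC)(C(C)C)[C@H]12 | intermediate
20 | vanillic acid | COc1cc(C(=O)O)ccc1O | starting material
21 | tert-butyldimethylsilyl 4-[(tert-butyldimethylsilyl)oxy]-3-methoxybenzoate | COc1cc(C(=O)O[Si](C)(C)C(C)(C)C)ccc1O[Si](C)(C)C(C)(C)C | intermediate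
22 | 4-[(tert-butyldimethylsilyl)oxy]-3-methoxybenzoic acid | COc1cc(C(=O)O)ccc1O[Si](C)(C)C(C)(C)C | intermediate
23 | 4-[(tert-butyldimethylsilyl)oxy]-3-methoxybenzoic 2,4,6-trichlorobenzoic anhydride | COc1cc(C(=O)OC(=O)c2c(Cl)cc(Cl)cc2Cl)ccc1O[Si](C)(C)C(C)(C)C | intermediate
24 | (3R,3aS,4S,6S,8aR)-6-hydroxy-6,8a-dimethyl-3-(propan-2-yl)-3-[(triethylsilyl)oxy]-1,2,3,3a,4,5,6,8a-octahydroazulen-4-yl 4-[(tert-butyldimethylsilyl)oxy]-3-methoxybenzoate | COc1cc(C(=O)O[C@H]2C[C@](C)(O)C=C[C@@]3(C)CC[C@@](O[Si](CC)(CC)CC)(C(C)C)[C@H]23)ccc1O[Si](C)(C)C(C)(C)C | intermediate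
25 | (3R,3aS,4S,6S,8aR)-3,6-dihydroxy-6,8a-dimethyl-3-(propan-2-yl)-1,2,3,3a,4,5,6,8a-octahydroazulen-4-yl 4-hydroxy-3-methoxybenzoate | COc1cc(C(=O)O[C@H]2C[C@](C)(O)C=C[C@@]3(C)CC[C@@](O)(C(C)C)[C@H]23)ccc1O | target

Total step count: 14. Longest linear sequence: 13 steps (steps 1–11, 13 and 14); step 12 prepares the acid fragment.

Steps most likely to fail

Step 10. The aldehyde may be attacked on the wrong face, so that the ring-closed product is mainly the C6 epimer. The fallback keeps that material and corrects C6 at the esterification. It sets out from 16: the same cyclisation would give the C6-epimeric hydroxy enone F1, and methylcerium addition as in step 11 would give the C6-epimeric diol F2. A Mitsunobu esterification of F2 with acid 22 (PPh3, diisopropyl azodicarboxylate, toluene, 0 °C → rt) would then form the ester with inversion at C6 and return to the route at 24.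

Step 11. Methyl transfer to C8 may show poor facial selectivity, or enter from the β face. The fallback builds the carbinol by oxygen transfer instead of carbon transfer, which reverses the outcome if both reagents prefer the same face. It sets out from 18: silylation (Et3SiCl, imidazole, DMF) would give the bis-silyl enone F3, and non-basic Lombardo methylenation (Zn, CH2Br2, TiCl4, THF/CH2Cl2) would give the exocyclic diene F4. Epoxidation of the 1,1-disubstituted alkene with dimethyldioxirane (acetone, −20 °C) would give the 8β-spiro-epoxide F5, and hydride opening at the primary carbon (LiEt3BH, THF, 0 °C) would give the tertiary alcohol F6. Selective removal of the secondary silyl ether (pyridinium p-toluenesulfonate, MeOH, 0 °C) would return to the route at 19.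

Step 8. The thermally labile carbenoid may decompose before it adds, or the (Z)-geometry may erode when the amine is released. The fallback introduces bromine by enol silane bromination instead of carbenoid homologation. It sets out from 13: MeMgBr (THF, −78 → 0 °C) would give the (Z)-methyl enone F7, and kinetic enolisation of the only enolisable position (LiN(SiMe3)2, Me3SiCl, THF, −78 °C) would give the 2-silyloxydiene F8. N-Bromosuccinimide (THF, −78 °C) would then give the bromomethyl ketone and return to the route at 15.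

Further compounds
F1 | step 10 | (3R,3aS,4R,8aR)-4-hydroxy-8a-methyl-3-(propan-2-yl)-3-[(triethylsilyl)oxy]-2,3,3a,4,5,8a-hexahydroazulen-6(1H)-one (C6 epimer of 18) | O[C@@H]1CC(=O)C=C[C@@]2(C)CC[C@@](O[Si](CC)(CC)CC)(C(C)C)[C@H]12
F2 | step 10 | (3R,3aS,4R,6S,8aR)-6,8a-dimethyl-3-(propan-2-yl)-3-[(triethylsilyl)oxy]-1,2,3,3a,4,5,6,8a-octahydroazulene-4,6-diol (C6 epimer of 19) | O[C@@H]1C[C@](C)(O)C=C[C@@]2(C)CC[C@@](O[Si](CC)(CC)CC)(C(C)C)[C@H]12
F3 | step 11 | (3R,3aS,4S,8aR)-8a-methyl-3-(propan-2-yl)-3,4-bis[(triethylsilyl)oxy]-2,3,3a,4,5,8a-hexahydroazulen-6(1H)-one | CC[Si](CC)(CC)O[C@H]1CC(=O)C=C[C@@]2(C)CC[C@@](O[Si](CC)(CC)CC)(C(C)C)[C@H]12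
F4 | step 11 | (3R,3aS,4S,8aR)-8a-methyl-6-methylidene-3-(propan-2-yl)-3,4-bis[(triethylsilyl)oxy]-1,2,3,3a,4,5,6,8a-octahydroazulene | CC[Si](CC)(CC)O[C@H]1CC(=C)C=C[C@@]2(C)CC[C@@](O[Si](CC)(CC)CC)(C(C)C)[C@H]12
F5 | step 11 | spiro-epoxide of F4 at the exocyclic alkene, oxirane oxygen on the β face of C8, other centres as in F4 | CC[Si](CC)(CC)O[C@H]1C[C@@]3(CO3)C=C[C@@]2(C)CC[C@@](O[Si](CC)(CC)CC)(C(C)C)[C@H]12
F6 | step 11 | (3R,3aS,4S,6S,8aR)-6,8a-dimethyl-3-(propan-2-yl)-3,4-bis[(triethylsilyl)oxy]-1,2,3,3a,4,5,6,8a-octahydroazulen-6-ol | CC[Si](CC)(CC)O[C@H]1C[C@](C)(O)C=C[C@@]2(C)CC[C@@](O[Si](CC)(CC)CC)(C(C)C)[C@H]12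
F7 | step 8 | (3Z)-4-[(1R,2R,3R)-2-(dimethoxymethyl)-1-methyl-3-(propan-2-yl)-3-[(triethylsilyl)oxy]cyclopentyl]but-3-en-2-one | COC(OC)[C@H]1[C@](O[Si](CC)(CC)CC)(C(C)C)CC[C@]1(C)/C=C\C(C)=O
F8 | step 8 | ({(3Z)-4-[(1R,2R,3R)-2-(dimethoxymethyl)-1-methyl-3-(propan-2-yl)-3-[(triethylsilyl)oxy]cyclopentyl]buta-1,3-dien-2-yl}oxy)trimethylsilane | COC(OC)[C@H]1[C@](O[Si](CC)(CC)CC)(C(C)C)CC[C@]1(C)/C=C\C(=C)O[Si](C)(C)C
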